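The numbers in the tables stem from a simulated flask from invented constants; the scatter is artificial.

Per minute, the loss of G after the feed had ended was the figure I read from the two earlier runs, and I asked what set it.

all flasks: J 1 mol%

|  | G | E | remark | time |
|---|---|---|---|---|
| north-east | 18 mM (fed, over 40 min) | 0.15 mM | run made earlier |  |
| east | 39 mM (fed, over 40 min) | 0.15 mM | run made earlier |  |
| Monday's | 15 mM (fed, over 40 min) | 0.150 mM |  | 2.5 h |
| Wednesday's | 30 mM (fed, over 40 min) | 0.150 mM |  | 2.5 h |

| run | time / min | Q / % | G / % |
|---|---|---|---|
| north-east | 5.00 | 0.5 | 12.8 |
| north-east | 15.0 | 0.4 | 37.2 |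
| north-east | 25.0 | 2.3 | 61.1 |
| north-east | 40.0 | 6.0 | 94.4 |
| north-east | 60.0 | 13.5 | 87.1 |
| north-east | 80.0 | 18.6 | 81.7 |
| east | 5.00 | 0 | 12.6 |
| east | 15.0 | 1.4 | 35.8 |
| east | 25.0 | 4.0 | 58.4 |
| east | 40.0 | 14.6 | 85.4 |
| east | 60.0 | 30.8 | 68.9 |
| east | 80.0 | 47.0 | 52.9 |

(standard deviation of a reading: 0.5 percentage points)

- the average divides the monomer in chains by the number of chains begun, living and dead together
- the earlier runs were read with a standard deviation of 0.5 percentage points
- the earlier runs do not show the number of chains; that part of a forecast is a guess
- percentages count the whole charge, also what has not yet gone in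

1. which of the two ends with the longer chains by the average number of monomer units in a chain (chains begun, living or dead) ("neither" if they lie within 10%) (Monday's / Wednesday's / neither)
2. average number of monomer units in a chain (chains begun, living or dead) at the end, Monday's
3. average number of monomer units in a chain (chains begun, living or dead) at the end, Wednesday's

At 80.0 min in the east run the Q and G readings sum to 99.9%, so I counted reacted G as Q. I read G from 40.0 min to 80.0 min as a pseudo-first-order decay. The north-east readings fell from 94.4% to 81.7%, a constant of 0.00361 /min. The east readings fell from 85.4% to 52.9%, a constant of 0.0120 /min.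

E was charged at 0.15 mM in both runs, while J charged was 0.180 mM in north-east and 0.390 mM in east. I drew a straight line through the two readings. That gives 0.0398 /mM/min, the rise of the constant per millimolar of J charged, with the E charge and the loading held and G rising along with J, which I call the gain.

Wednesday's charges 0.300 mM of J and Monday's 0.150 mM, so the gain, counted from the north-east run, gave me 0.00839 /min and 0.00242 /min. I let each constant act on the whole charge from the end of the feed to the asked time, which gave Q shares of 60.3% for Wednesday's and 23.4% for Monday's. Guessing one chain per J charged, I divided each share by the loading and got 60.3 and 23.4.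

The forecast said Wednesday's, with 22 for Monday's and 70 for Wednesday's, on the ground that “E evidently deactivates initiator or chains”. My Wednesday's figure stood lower than its 70.

The flask gave 32.4 for Monday's and 80.7 for Wednesday's, so Wednesday's ended longer, with Q at 28.8% and 71.5% of the G charged. From the feed's end to the asked time, the states give average constants of 0.00262 /min for Monday's and 0.0104 /min for Wednesday's. The gap between them is 0.00779 /min, whereas the gain across the two J charges gives a smaller 0.00597 /min.

    G + Z → D + Q (k = 21.0 /M/min)
    D + E → L (k = 500 /M/min)
    J → Z (k = 0.0150 /min)
    G + D → Q + D, rate k4*[D]*[G] (k = 120 /M/min)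

The neighbour with 4 mol% of J on Monday's charge of G is charged with 0.600 mM of J, beyond the east run's 0.390 mM, and its G does not rise along with J, so the gain is stretched here. There the gain gave 0.0203 /min, a Q share of 89.3% and, at one chain per J, an average of 22.3. The computed flask left 2.37% of the G and reached an average of 30.5.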